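**Amounts and the product excess**

all flasks: left-handed substrate 37 mM; right-handed substrate 37 mM; racemization catalyst 0.74 mM

|  | partner | free catalyst | remark | time |
|---|---|---|---|---|
| Thursday's | 46 mM | 2.3 mM | run made earlier |  |
| Sunday's | 69 mM | 2.3 mM | run made earlier |  |
| Wednesday's | 92.5 mM | 3.4 mM | run made earlier |  |
| summer | 92.5 mM | 2.3 mM |  | 5.0 d |
| winter | 92.5 mM | 2.3 mM |  | 8.0 d |

| run | time / d | left-handed product / % | right-handed product / % | left-handed substrate / % |
|---|---|---|---|---|
| Thursday's | 0.500 | 5.9 | 0 | 45.2 |
| Thursday's | 1.04 | 7.1 | 2.9 | 44.7 |
| Thursday's | 1.67 | 4.6 | 2.9 | 45.8 |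
| Thursday's | 2.08 | 6.3 | 3.8 | 43.2 |
| Thursday's | 2.50 | 8.6 | 2.1 | 43.0 |
| Thursday's | 3.00 | 9.2 | 3.4 | 44.2 |
| Sunday's | 0.250 | 5.7 | 2.4 | 43.9 |
| Sunday's | 0.417 | 7.8 | 2.3 | 43.2 |
| Sunday's | 0.625 | 7.9 | 2.8 | 42.6 |
| Sunday's | 1.04 | 8.9 | 4.2 | 43.2 |
| Sunday's | 1.67 | 10.9 | 5.4 | 41.8 |
| Sunday's | 3.00 | 11.7 | 2.6 | 42.6 |
| Wednesday's | 0.250 | 9.9 | 4.5 | 39.7 |
| Wednesday's | 0.417 | 11.4 | 4.7 | 40.4 |
| Wednesday's | 0.833 | 11.5 | 6.8 | 39.1 |
| Wednesday's | 1.67 | 15.6 | 5.6 | 39.5 |
| Wednesday's | 3.00 | 15.3 | 4.7 | 39.6 |

(readings scatter by 1 percentage point)

- free catalyst is single-handed; left-handed substrate and right-handed substrate are mirror images of each other, charged as a racemate, each of them at the stated concentration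
- on the list of suspects stand: partner -> decomposed reagent; 2 free catalyst -> spent catalyst; partner + free catalyst + right-handed substrate -> free catalyst + right-handed product; partner + free catalyst + left-handed substrate -> free catalyst + left-handed product; left-handed substrate + racemization catalyst <-> right-handed substrate + racemization catalyst
- an excess is the difference of the two amounts in percent of their sum
- an excess is below zero if the other one leads

1. the flask that ends with the higher excess of left-handed product over right-handed product in the product, or "neither" when 2 percentage points or less lies between them (summer / winter / neither)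
2. excess of left-handed product over right-handed product in the product at the end, summer
3. excess of left-handed product over right-handed product in the product at the end, winter

1. At Wednesday's last reading the two products stand at 15.3% and 4.7% of the substrates charged, which accounts for 16.0% of Wednesday's partner charge. Yet left-handed product reads 15.6% at 1.67 d and 15.3% at 3.00 d. The reading taken here of Wednesday's stall is a loss of free catalyst to spent catalyst, one of the listed suspects.

2. The balance gives the right-handed substrate. In Wednesday's run it leads the left-handed substrate by 6.2 percentage points at 0.250 d, but by 0.8 points at 3.00 d. These readings, each with its scatter, fit the racemization catalyst closing the gap.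

3. With the substrate near racemic, the product ratio should reflect the catalyst's selectivity factor. Summed over the runs, left-handed product reads 158% and right-handed product 61.1%. Their ratio is 2.59.

4. This gives the pooled excess, the difference of those sums in percent of their total: 44.3%. I commit to it for summer and winter, which differ in time, and so to "neither".

5. The weak link is pooling across recipes. Wednesday's readings alone give 41.6%, and Thursday's give 46.8%. That span puts a range on the value, but summer and winter have the same charges, so "neither" stands.

**The forecast**

The forecast says neither, with 46% (40% to 52%) for summer and 46% (40% to 52%) for winter, slightly above my number: “Racemization therefore keeps the substrate near racemic”.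

**The result**

    partner → decomposed reagent (k = 8.21 × 10⁻⁷ s⁻¹)
    2 free catalyst → spent catalyst (k = 0.0761 L mol⁻¹ s⁻¹)
    partner + free catalyst + right-handed substrate → free catalyst + right-handed product (k = 0.0518 L² mol⁻² s⁻¹)
    partner + free catalyst + left-handed substrate → free catalyst + left-handed product (k = 0.139 L² mol⁻² s⁻¹)
    left-handed substrate + racemization catalyst ⇌ right-handed substrate + racemization catalyst, rate k5*[racemization catalyst]*[left-handed substrate] forward; the back reaction follows from the equilibrium constant (k = 0.00695 L mol⁻¹ s⁻¹)

The answer is neither: summer ends at 43.2% and winter at 43.3%. A neighbouring flask takes winter's recipe with 5.8 mM of free catalyst and ends with 18.4% as left-handed product. The carried excess of 44.3% then gives 7.10% of right-handed product. The flask holds 7.40%, and its excess is 42.7%.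

The earlier runs and the new flask were generated by integration for an exercise; the scatter is artificial.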